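**Plan**

1. Cuts: C2'–C3' (sp3–sp2 Suzuki–Miyaura) gives a 2-vinylchroman and an (E)-vinyl iodide diol. In the chroman, O1–C8a and C2–C3 are cut together, then C1'=C2' (Wittig) and C6–O. In the iodide, C4'–CH3 (carboalumination) and C5'–C6' (propargylation at C1 of geraniol) are cut.
2. Enabling feature: in the pyran ring (O1, C2, C3, C4, C4a, C8a) C3 and C8a stand 1,4 across C4–C4a of the benzo ring. One temporary C4 ketone makes C3 an enolate carbon and activates C8a–F for ipso attack, and C2 (O1, CH3, C1') is the ketone carbon of pyruvate, so the ring is a C=O laid across an aryl 1,4-dipole.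
3. Forward, chroman: the enolsilane of 2'-fluoro-3'-methylacetophenone and methyl pyruvate give the chroman-4-one ester in one flask with [Cu((R,R)-t-Bu-box)](OTf)2. The C4 carbonyl is then hydrogenolysed, C6–OH is installed by C–H borylation ([Ir(OMe)(cod)]2) and oxidation, and the ester is taken to the vinyl group.
4. Forward, chain: geraniol is epoxidised asymmetrically, its C1 triflate is displaced by lithiated 1-(trimethylsilyl)propyne, and the epoxide is hydrolysed. Carboalumination/iodination, hydroboration/Suzuki union and desilylation finish the route.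
5. Stereochemistry: C2 comes from the copper catalyst in the aldol stage. C7' and C8' come from the tartrate-controlled epoxidation (C7'–O kept, C8' inverted on hydrolysis). The C3'=C4' (E) geometry comes from syn-carbometalation.

Key step: step 2

Assumption: locants follow the chroman skeleton (O1, C2, C3, C4, C4a, C5–C8, C8a) and primed numbers the side chain from C1' (on C2) to C13'; compounds 1, 3, 12 and 14 are taken as purchasable; t-Bu-box is 2,2'-(propane-2,2-diyl)bis[(4R)-4-tert-butyl-4,5-dihydro-1,3-oxazole].

**Route**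

Step 1
Reactants: 1 1-(2-fluoro-3-methylphenyl)ethan-1-one
Product: 2 {[1-(2-fluoro-3-methylphenyl)ethenyl]oxy}trimethylsilane
Conditions: TMSOTf, Et3N, CH2Cl2, 0 °C
Reagents that add atoms: trimethylsilyl trifluoromethanesulfonate C[Si](C)(C)OS(=O)(=O)C(F)(F)F
Why: Soft enolisation of an aryl methyl ketone (silyl enol ether formation) can give only the terminal enolsilane, and the aryl fluoride is inert.

Step 2
Reactants: 2 {[1-(2-fluoro-3-methylphenyl)ethenyl]oxy}trimethylsilane; 3 methyl pyruvate
Product: 5 methyl (2R)-2,8-dimethyl-4-oxo-3,4-dihydro-2H-chromene-2-carboxylate, via aldol silyl ether 4 (not isolated)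
Conditions: [Cu((R,R)-t-Bu-box)](OTf)2 (10 mol %), THF, −78 °C; then CsF (1.5 equiv), DMF, 0 → 40 °C
Reagents that add atoms: none
Why: Proposed new method: the bis(oxazoline) complex of divalent copper binds methyl pyruvate as a five-membered chelate through both carbonyl oxygens, the CH2 carbon of 2 adds to the ketone face left open by the tert-butyl groups (C2–C3 bond, silyl transfer to O1 gives 4), and fluoride then frees the O1 alkoxide, which attacks C8a ortho to the C4 ketone and expels fluoride, which leaves as Me3SiF. The closest known reaction types are the copper-bis(oxazoline)-catalysed Mukaiyama aldol addition of enolsilanes to pyruvate esters and the base-mediated SNAr cyclisation of 2-fluoroaryl β-hydroxy ketones to chroman-4-ones; their merger in one flask is the new element. The pyranone ring closes by six-membered addition–elimination at C8a (6-endo-trig with respect to the C4a=C8a bond conjugated to the C4 carbonyl, through a Meisenheimer intermediate). The C2 stereocentre is set by the ligand alone: the (S,S) antipode is known to direct enolsilanes to the si face of chelated pyruvate, so the (R,R) ligand should give re-face attack and (R)-4. The step needs enantioface selectivity in the aldol stage and a ring closure that outruns retro-aldol cleavage of the O1 alkoxide and base-induced ring opening of 5; the one C4 carbonyl that makes C3 nucleophilic also activates C8a–F, the closure is intramolecular and six-membered, and fluoride is the only base present.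

Step 3
Reactants: 5 methyl (2R)-2,8-dimethyl-4-oxo-3,4-dihydro-2H-chromene-2-carboxylate
Product: 6 methyl (2R)-2,8-dimethylchromane-2-carboxylate
Conditions: H2 (5 bar), Pd/C, AcOH, 70 °C
Reagents that add atoms: none
Why: Acidic hydrogenolysis of the aryl ketone through the benzylic alcohol removes the C4 helper, as is usual for chroman-4-ones; C2 has no α-hydrogen and the O1–C8a aryl ether is not benzylic, so ring and stereocentre should be untouched.

Step 4
Reactants: 6 methyl (2R)-2,8-dimethylchromane-2-carboxylate
Product: 8 methyl (2R)-6-hydroxy-2,8-dimethylchromane-2-carboxylate, via aryl boronate 7 (not isolated)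
Conditions: B2pin2, [Ir(OMe)(cod)]2 (1.5 mol %), dtbpy (3 mol %), THF, 80 °C; then NaBO3·4H2O, THF/H2O, 23 °C
Reagents that add atoms: bis(pinacolato)diboron CC1(C)OB(OC1(C)C)B1OC(C)(C)C(C)(C)O1 (boryl group of 7); sodium perborate [Na+].[O-]B1OO1 (oxygen at C6 of 8)
Why: Arene C–H borylation with this iridium catalyst is sterically controlled, and C6–H is the only ring C–H without an ortho substituent (C5–H lies next to C4a, C7–H next to C8–CH3), so boron should enter para to O1; perborate oxidation of the aryl boronate then gives the phenol with the ester intact.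

Step 5
Reactants: 8 methyl (2R)-6-hydroxy-2,8-dimethylchromane-2-carboxylate
Product: 9 methyl (2R)-2,8-dimethyl-6-[(triisopropylsilyl)oxy]chromane-2-carboxylate
Conditions: TIPSCl, imidazole, DMF, 23 °C
Reagents that add atoms: chlorotriisopropylsilane CC(C)[Si](Cl)(C(C)C)C(C)C
Why: Silylation of the phenol gives an aryl silyl ether that should survive hydride, ylide, borane and aqueous carbonate and fall to fluoride at the end.

Step 6
Reactants: 9 methyl (2R)-2,8-dimethyl-6-[(triisopropylsilyl)oxy]chromane-2-carboxylate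
Product: 10 (2R)-2,8-dimethyl-6-[(triisopropylsilyl)oxy]chromane-2-carbaldehyde
Conditions: i-Bu2AlH (1.1 equiv), CH2Cl2, −78 °C; aq. potassium sodium tartrate
Reagents that add atoms: none
Why: Half-reduction of the α-alkoxy ester stops at the chelated aluminium hemiacetal at −78 °C and gives the aldehyde on work-up; the quaternary C2 cannot epimerise.

Step 7
Reactants: 10 (2R)-2,8-dimethyl-6-[(triisopropylsilyl)oxy]chromane-2-carbaldehyde
Product: 11 {[(2R)-2-ethenyl-2,8-dimethylchroman-6-yl]oxy}triisopropylsilane
Conditions: Ph3PCH3Br, KOtBu, THF, 0 → 23 °C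
Reagents that add atoms: methyltriphenylphosphonium bromide C[P+](c1ccccc1)(c1ccccc1)c1ccccc1.[Br-]
Why: Wittig methylenation of a non-enolisable aldehyde supplies C2' and the vinyl handle for hydroboration.

Step 8
Reactants: 12 geraniol
Product: 13 [(2S,3S)-3-methyl-3-(4-methylpent-3-en-1-yl)oxiran-2-yl]methanol
Conditions: Ti(OiPr)4 (5 mol %), L-(+)-diisopropyl tartrate (6 mol %), t-BuOOH, 4 Å MS, CH2Cl2, −20 °C
Reagents that add atoms: tert-butyl hydroperoxide CC(C)(C)OO
Why: Sharpless asymmetric epoxidation is directed by the allylic hydroxyl, which selects the 2,3-alkene over the 6,7-alkene, and the L-(+)-tartrate sets the (2S,3S) configuration (later C7' and C8').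

Step 9
Reactants: 13 [(2S,3S)-3-methyl-3-(4-methylpent-3-en-1-yl)oxiran-2-yl]methanol; 14 trimethyl(prop-1-yn-1-yl)silane
Product: 17 trimethyl{4-[(2S,3S)-3-methyl-3-(4-methylpent-3-en-1-yl)oxiran-2-yl]but-1-yn-1-yl}silane, via epoxy triflate 15 (not isolated), via 3-lithio-1-(trimethylsilyl)propyne 16 (not isolated)
Conditions: 13, n-BuLi then Tf2O, Et2O, −78 °C; 14, n-BuLi, THF, −20 °C; combine, −78 → −30 °C
Reagents that add atoms: trifluoromethanesulfonic anhydride O=S(=O)(OS(=O)(=O)C(F)(F)F)C(F)(F)F (triflyl group of 15); n-butyllithium [Li]CCCC (lithium of 16)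
Why: SN2 displacement of a primary triflate by the propargylic carbon of the silyl-capped propargyl lithium (the silyl group favours the acetylenic over the allenic product) forms C5'–C6' at low temperature, where the hindered trisubstituted epoxide should not be attacked.

Step 10
Reactants: 17 trimethyl{4-[(2S,3S)-3-methyl-3-(4-methylpent-3-en-1-yl)oxiran-2-yl]but-1-yn-1-yl}silane
Product: 18 (5S,6R)-6,10-dimethyl-1-(trimethylsilyl)undec-9-en-1-yne-5,6-diol
Conditions: HClO4 (cat.), THF/H2O, 0 °C
Reagents that add atoms: water O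
Why: Acid-catalysed epoxide hydrolysis: water should attack the protonated epoxide at the tertiary carbon from the rear (inversion at C8'), while the C7'–O bond is kept, which gives the (7'S,8'R) anti-diol.

Step 11
Reactants: 18 (5S,6R)-6,10-dimethyl-1-(trimethylsilyl)undec-9-en-1-yne-5,6-diol
Product: 19 (5S,6R)-6,10-dimethylundec-9-en-1-yne-5,6-diol
Conditions: K2CO3, MeOH, 23 °C
Reagents that add atoms: none
Why: Methanolysis of the alkynyl–silicon bond (protodesilylation) frees the terminal alkyne without touching the diol or the alkene.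

Step 12
Reactants: 19 (5S,6R)-6,10-dimethylundec-9-en-1-yne-5,6-diol
Product: 21 (1E,5S,6R)-1-iodo-2,6,10-trimethylundeca-1,9-diene-5,6-diol, via alkenylalane 20 (not isolated)
Conditions: AlMe3 (5 equiv), Cp2ZrCl2 (0.5 equiv), CH2Cl2, 0 → 23 °C; then I2, THF, −30 → 0 °C; aq. potassium sodium tartrate
Reagents that add atoms: trimethylaluminium C[Al](C)C; iodine II
Why: Negishi zirconium-catalysed carboalumination adds methyl and aluminium syn across the terminal alkyne with methyl on the inner carbon, and iodinolysis with retention gives the (E)-iodide; the hydroxyl groups travel as aluminium alkoxides and the trisubstituted alkene is inert.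

Step 13
Reactants: 11 {[(2R)-2-ethenyl-2,8-dimethylchroman-6-yl]oxy}triisopropylsilane; 21 (1E,5S,6R)-1-iodo-2,6,10-trimethylundeca-1,9-diene-5,6-diol
Product: 23 (6R,7S,10E)-13-{(2S)-2,8-dimethyl-6-[(triisopropylsilyl)oxy]chroman-2-yl}-2,6,10-trimethyltrideca-2,10-diene-6,7-diol, via alkylborane 22 (not isolated)
Conditions: 11, 9-BBN, THF, 0 → 23 °C; then 21, PdCl2(dppf) (5 mol %), AsPh3, Cs2CO3, DMF/H2O, 23 °C
Reagents that add atoms: 9-borabicyclo[3.3.1]nonane B1C2CCCC1CCC2 (boryl group of 22)
Why: B-alkyl Suzuki–Miyaura coupling: anti-Markovnikov hydroboration of the vinyl group gives the primary alkylborane, which couples after oxidative addition of the vinyl iodide to zerovalent palladium with retention of the E geometry, and free hydroxyl groups are tolerated.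

Step 14
Reactants: 23 (6R,7S,10E)-13-{(2S)-2,8-dimethyl-6-[(triisopropylsilyl)oxy]chroman-2-yl}-2,6,10-trimethyltrideca-2,10-diene-6,7-diol
Product: 24 (2S)-2-[(3E,7S,8R)-7,8-dihydroxy-4,8,12-trimethyltrideca-3,11-dien-1-yl]-2,8-dimethylchroman-6-ol
Conditions: Bu4NF, THF, 0 °C, degassed; aq. NH4Cl
Reagents that add atoms: none
Why: Fluoride cleavage of the aryl silyl ether releases the phenol under conditions that leave the diol, the alkenes and the chroman untouched.

**Compound list**

1 | 1-(2-fluoro-3-methylphenyl)ethan-1-one | CC(=O)c1cccc(C)c1F | starting material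
2 | {[1-(2-fluoro-3-methylphenyl)ethenyl]oxy}trimethylsilane | C=C(O[Si](C)(C)C)c1cccc(C)c1F | intermediate
3 | methyl pyruvate | CC(=O)C(=O)OC | starting material
4 | methyl (2R)-4-(2-fluoro-3-methylphenyl)-2-methyl-4-oxo-2-[(trimethylsilyl)oxy]butanoate | COC(=O)[C@](C)(O[Si](C)(C)C)CC(=O)c1cccc(C)c1F | intermediate (not isolated)
5 | methyl (2R)-2,8-dimethyl-4-oxo-3,4-dihydro-2H-chromene-2-carboxylate | COC(=O)[C@@]1(C)CC(=O)c2cccc(C)c2O1 | intermediate
6 | methyl (2R)-2,8-dimethylchromane-2-carboxylate | COC(=O)[C@@]1(C)CCc2cccc(C)c2O1 | intermediate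
7 | methyl (2R)-2,8-dimethyl-6-(4,4,5,5-tetramethyl-1,3,2-dioxaborolan-2-yl)chromane-2-carboxylate | COC(=O)[C@@]1(C)CCc2cc(B3OC(C)(C)C(C)(C)O3)cc(C)c2O1 | intermediate (not isolated)
8 | methyl (2R)-6-hydroxy-2,8-dimethylchromane-2-carboxylate | COC(=O)[C@@]1(C)CCc2cc(O)cc(C)c2O1 | intermediate
9 | methyl (2R)-2,8-dimethyl-6-[(triisopropylsilyl)oxy]chromane-2-carboxylate | COC(=O)[C@@]1(C)CCc2cc(O[Si](C(C)C)(C(C)C)C(C)C)cc(C)c2O1 | intermediate
10 | (2R)-2,8-dimethyl-6-[(triisopropylsilyl)oxy]chromane-2-carbaldehyde | O=C[C@@]1(C)CCc2cc(O[Si](C(C)C)(C(C)C)C(C)C)cc(C)c2O1 | intermediate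
11 | {[(2R)-2-ethenyl-2,8-dimethylchroman-6-yl]oxy}triisopropylsilane | C=C[C@@]1(C)CCc2cc(O[Si](C(C)C)(C(C)C)C(C)C)cc(C)c2O1 | intermediate
12 | geraniol, (2E)-3,7-dimethylocta-2,6-dien-1-ol | CC(C)=CCC/C(C)=C/CO | starting material
13 | [(2S,3S)-3-methyl-3-(4-methylpent-3-en-1-yl)oxiran-2-yl]methanol | CC(C)=CCC[C@]1(C)O[C@H]1CO | intermediate
14 | trimethyl(prop-1-yn-1-yl)silane | CC#C[Si](C)(C)C | starting material
15 | [(2S,3S)-3-methyl-3-(4-methylpent-3-en-1-yl)oxiran-2-yl]methyl trifluoromethanesulfonate | CC(C)=CCC[C@]1(C)O[C@H]1COS(=O)(=O)C(F)(F)F | intermediate (not isolated)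
16 | 3-lithio-1-(trimethylsilyl)prop-1-yne | [Li]CC#C[Si](C)(C)C | intermediate (not isolated)
17 | trimethyl{4-[(2S,3S)-3-methyl-3-(4-methylpent-3-en-1-yl)oxiran-2-yl]but-1-yn-1-yl}silane | CC(C)=CCC[C@]1(C)O[C@H]1CCC#C[Si](C)(C)C | intermediate
18 | (5S,6R)-6,10-dimethyl-1-(trimethylsilyl)undec-9-en-1-yne-5,6-diol | CC(C)=CCC[C@@](C)(O)[C@@H](O)CCC#C[Si](C)(C)C | intermediate
19 | (5S,6R)-6,10-dimethylundec-9-en-1-yne-5,6-diol | CC(C)=CCC[C@@](C)(O)[C@@H](O)CCC#C | intermediate
20 | (E)-alkenyl(dimethyl)alane of 19 with both hydroxyl groups as dimethylaluminium alkoxides | CC(C)=CCC[C@@](C)(O[Al](C)C)[C@@H](O[Al](C)C)CC/C(C)=C/[Al](C)C | intermediate (not isolated)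
21 | (1E,5S,6R)-1-iodo-2,6,10-trimethylundeca-1,9-diene-5,6-diol | CC(C)=CCC[C@@](C)(O)[C@@H](O)CC/C(C)=C/I | intermediate
22 | 9-(2-{(2S)-2,8-dimethyl-6-[(triisopropylsilyl)oxy]chroman-2-yl}ethyl)-9-borabicyclo[3.3.1]nonane | C(C[C@@]1(C)CCc2cc(O[Si](C(C)C)(C(C)C)C(C)C)cc(C)c2O1)B1C2CCCC1CCC2 | intermediate (not isolated)
23 | (6R,7S,10E)-13-{(2S)-2,8-dimethyl-6-[(triisopropylsilyl)oxy]chroman-2-yl}-2,6,10-trimethyltrideca-2,10-diene-6,7-diol | CC(C)=CCC[C@@](C)(O)[C@@H](O)CC/C(C)=C/CC[C@@]1(C)CCc2cc(O[Si](C(C)C)(C(C)C)C(C)C)cc(C)c2O1 | intermediate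
24 | (2S)-2-[(3E,7S,8R)-7,8-dihydroxy-4,8,12-trimethyltrideca-3,11-dien-1-yl]-2,8-dimethylchroman-6-ol | CC(C)=CCC[C@@](C)(O)[C@@H](O)CC/C(C)=C/CC[C@@]1(C)CCc2cc(O)cc(C)c2O1 | target

**Count and risks**

Total steps: 14. Longest linear sequence: 9 steps (steps 1–7, 13, 14); the side-chain branch has 5 steps (8–12) before the union.

Steps most likely to fail:

1. Step 2 (proposed new method). The freed O1 alkoxide may revert by retro-aldol cleavage before it closes on C8a, and the product may open and reclose under base through its C3 enolate. Either process would lower the enantiomeric purity at C2, and a ring activated only by the ortho ketone may close too slowly. The fallback uses known chemistry, sets out from methyl pyruvate 3 and comes back at 6. Bought 1-(2-bromo-3-methylphenyl)ethan-1-one F1 is converted with TMSOTf/Et3N into its enolsilane F2. The same copper-catalysed Mukaiyama aldol addition to 3, stopped by acidic desilylation, gives methyl (2R)-4-(2-bromo-3-methylphenyl)-2-hydroxy-2-methyl-4-oxobutanoate F3. Ionic hydrogenation (Et3SiH, TFA, 50 °C) removes the ketone, and with it any retro-aldol path, to give the hydroxy ester F4. Palladium-catalysed intramolecular C–O coupling of the tertiary alcohol with the aryl bromide (Pd(OAc)2, 2-(di-tert-butylphosphino)-1,1'-binaphthyl, Cs2CO3, toluene, 80 °C; Buchwald–Hartwig etherification) then closes O1–C8a to give 6.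

2. Step 9. The epoxy triflate may ionise or decompose before it is displaced, the propargyl lithium may react through its allenic end, or it may attack the epoxide. The fallback forms C5'–C6' by opening a terminal epoxide instead; it sets out from 13 and comes back at 18. Acid-catalysed hydrolysis of 13 (HClO4, THF/H2O) gives (2S,3R)-3,7-dimethyloct-6-ene-1,2,3-triol F5. Selective sulfonylation of the primary hydroxyl (TsCl, Et3N, cat. Bu2SnO) gives the tosylate F6. With an excess of 16 (THF, −78 → 0 °C) the C2 alkoxide closes to the terminal epoxide (2R)-6-methyl-2-[(2S)-oxiran-2-yl]hept-5-en-2-ol F7, which 16 should open at its CH2 group to give 18 directly.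

3. Step 10. Partial ionisation at the tertiary carbon would scramble C8', attack of water at C7' would give the enantiomeric diol, and the acid may draw the C11'=C12' alkene or the new tertiary hydroxyl into ether formation. The fallback sets both C–O bonds by SN2 steps only; it sets out from geraniol 12 and comes back at 18. Sharpless epoxidation with D-(−)-diisopropyl tartrate gives [(2R,3R)-3-methyl-3-(4-methylpent-3-en-1-yl)oxiran-2-yl]methanol F8. Aqueous NaOH in t-BuOH at 70 °C (Payne rearrangement, then hydroxide opening of the terminal epoxide at C1) inverts C2 through the C1 alkoxide and leaves the C3–O bond alone, so the same triol F5 results without any substitution at the tertiary carbon. Tosylation to F6 and reaction with 16, as in the fallback for step 9, then lead to 18.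

**Further compounds**

F1 | step 2 | 1-(2-bromo-3-methylphenyl)ethan-1-one | CC(=O)c1cccc(C)c1Br
F2 | step 2 | {[1-(2-bromo-3-methylphenyl)ethenyl]oxy}trimethylsilane | C=C(O[Si](C)(C)C)c1cccc(C)c1Br
F3 | step 2 | methyl (2R)-4-(2-bromo-3-methylphenyl)-2-hydroxy-2-methyl-4-oxobutanoate | COC(=O)[C@](C)(O)CC(=O)c1cccc(C)c1Br
F4 | step 2 | methyl (2R)-4-(2-bromo-3-methylphenyl)-2-hydroxy-2-methylbutanoate | COC(=O)[C@](C)(O)CCc1cccc(C)c1Br
F5 | step 9 | (2S,3R)-3,7-dimethyloct-6-ene-1,2,3-triol | CC(C)=CCC[C@@](C)(O)[C@@H](O)CO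
F6 | step 9 | (2S,3R)-2,3-dihydroxy-3,7-dimethyloct-6-en-1-yl 4-methylbenzenesulfonate | CC(C)=CCC[C@@](C)(O)[C@@H](O)COS(=O)(=O)c1ccc(C)cc1
F7 | step 9 | (2R)-6-methyl-2-[(2S)-oxiran-2-yl]hept-5-en-2-ol | CC(C)=CCC[C@@](C)(O)[C@@H]1CO1
F8 | step 10 | [(2R,3R)-3-methyl-3-(4-methylpent-3-en-1-yl)oxiran-2-yl]methanol | CC(C)=CCC[C@@]1(C)O[C@@H]1CO
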